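## Retrosynthetic overview

- The strategy rests on the two 3-methylbut-2-enyl chains at C6 and C8 of benzo ring A, the two carbons ortho to the C7 hydroxyl. Each is an allyl group whose terminal CH2 is exchanged for C(CH3)2, so the target flavanone 16 is disconnected at both side-chain C=C bonds to the (2S)-6,8-diallylflavanone 12 and 2-methyl-2-butene (13) by a double cross-metathesis.
- 12 comes from silyl ether 11, made by rhodium-catalysed asymmetric 1,4-addition of 4-methoxyphenylboronic acid (10) to C2 of the pyranone ring of chromone 9; this sets the only stereocentre.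
- 9 comes from 7-hydroxychromone (1) by two rounds of O7-allylation with allyl bromide (2) and aromatic Claisen rearrangement (to C8, then to C6), followed by silylation. The substitution pattern is built before the stereocentre exists.
- Ring order: rings A and C are both present in 1 and ring B arrives with 10. No ring is formed in the route; the only ring event is saturation of C2–C3.

Key step: step 8

Assumption: the (S)-antipode of the biaryl bisphosphine is taken to deliver the aryl group to the C2 face that gives 2S, by the usual quadrant model for rhodium/atropisomeric bisphosphine additions to cyclic enones. The (R)-antipode is equally available should the sense prove reversed on this substrate.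

## Route

Step 1
Reactants: 1 7-hydroxy-4H-chromen-4-one; 2 allyl bromide
Product: 3 7-(allyloxy)-4H-chromen-4-one
Conditions: K2CO3, acetone, reflux
Reagents that add atoms: none
Why: Williamson ether synthesis, in which the acidic 7-OH (conjugated with the C4 carbonyl through C4a) is deprotonated by carbonate and the phenoxide displaces bromide from the allyl halide at oxygen.

Step 2
Reactants: 3 7-(allyloxy)-4H-chromen-4-one
Product: 5 8-allyl-7-hydroxy-4H-chromen-4-one, via C8 ortho-dienone 4 (not isolated)
Conditions: PhNEt2, 200 °C, Ar
Reagents that add atoms: none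
Why: Aromatic Claisen rearrangement ([3,3]-sigmatropic shift) gives dienone 4, which tautomerises to the phenol; C8 should be favoured because the C7–C8 bond has the higher double-bond character in the benzopyranone, and any 6-allyl isomer can be carried along since it converges on 8 after steps 3 and 4.

Step 3
Reactants: 5 8-allyl-7-hydroxy-4H-chromen-4-one; 2 allyl bromide
Product: 6 8-allyl-7-(allyloxy)-4H-chromen-4-one
Conditions: K2CO3, acetone, reflux
Reagents that add atoms: none
Why: Williamson ether synthesis as in step 1; the ortho allyl group does not hinder O-alkylation of the phenoxide by the unhindered primary allylic bromide.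

Step 4
Reactants: 6 8-allyl-7-(allyloxy)-4H-chromen-4-one
Product: 8 6,8-diallyl-7-hydroxy-4H-chromen-4-one, via C6 ortho-dienone 7 (not isolated)
Conditions: PhNEt2, 210 °C, Ar
Reagents that add atoms: none
Why: Second aromatic Claisen rearrangement; migration to the occupied C8 gives a dienone that cannot enolise and only reverts, so the allyl group should end up at C6, the one free ortho position, where dienone 7 tautomerises to the phenol, while the amine solvent suppresses acid-catalysed closure of the phenol onto an allyl group.

Step 5
Reactants: 8 6,8-diallyl-7-hydroxy-4H-chromen-4-one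
Product: 9 6,8-diallyl-7-[(tert-butyldimethylsilyl)oxy]-4H-chromen-4-one
Conditions: TBSCl, imidazole, DMAP (cat.), DMF, rt
Reagents that add atoms: tert-butyldimethylsilyl chloride, CC(C)(C)[Si](C)(C)Cl
Why: Imidazole-mediated O-silylation of the phenol; the free 7-OH would otherwise be deprotonated in step 6 and, as the phenoxide, deactivate the enone and protonate the aryl–rhodium species.

Step 6
Reactants: 9 6,8-diallyl-7-[(tert-butyldimethylsilyl)oxy]-4H-chromen-4-one; 10 4-methoxyphenylboronic acid
Product: 11 (2S)-6,8-diallyl-7-[(tert-butyldimethylsilyl)oxy]-2-(4-methoxyphenyl)chroman-4-one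
Conditions: [RhCl(C2H4)2]2 (cat.), (S)-MeO-BIPHEP analogue bearing bis(3,4,5-trifluorophenyl)phosphino groups (cat.), aq. KOH (cat.), toluene/H2O, 25 °C
Reagents that add atoms: none
Why: Hayashi–Miyaura asymmetric 1,4-addition, in which the aryl group passes from boron to rhodium, the aryl–rhodium species inserts the C2=C3 bond of the pyranone and water hydrolyses the rhodium enolate; the C2 stereocentre is set by the chiral bisphosphine, which exposes one face of the enone, and the electron-poor ligand keeps the reaction fast at ambient temperature so that 1,2-addition to the ketone and loss of the doubly ortho-shielded silyl ether should stay minor.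

Step 7
Reactants: 11 (2S)-6,8-diallyl-7-[(tert-butyldimethylsilyl)oxy]-2-(4-methoxyphenyl)chroman-4-one
Product: 12 (2S)-6,8-diallyl-7-hydroxy-2-(4-methoxyphenyl)chroman-4-one
Conditions: TBAF, AcOH (1:1), THF, 0 °C
Reagents that add atoms: none
Why: Fluoride-induced cleavage of the aryl silyl ether, driven by Si–F bond formation; the acetic acid buffer protonates the phenoxide at once so that base-induced retro-oxa-Michael ring opening to the chalcone, which would racemise C2, should not occur.

Step 8
Reactants: 12 (2S)-6,8-diallyl-7-hydroxy-2-(4-methoxyphenyl)chroman-4-one; 13 2-methyl-2-butene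
Product: 16 (2S)-7-hydroxy-2-(4-methoxyphenyl)-6,8-bis(3-methylbut-2-enyl)chroman-4-one, via 8-allyl-6-prenyl flavanone 14 (not isolated), via 6-allyl-8-prenyl flavanone 15 (not isolated)
Conditions: Grubbs second-generation catalyst (10 mol%), 2-methyl-2-butene (large excess)/CH2Cl2, 1,4-benzoquinone (20 mol%), 40 °C, sealed tube
Reagents that add atoms: none
Why: Olefin cross-metathesis by the Chauvin mechanism: the ruthenium carbene engages each monosubstituted allyl alkene of 12, and [2+2] cycloaddition/cycloreversion with 2-methyl-2-butene exchanges the terminal =CH2 for =C(CH3)2 with loss of propene, first at one chain (14 or 15) and then at the other. The closest known reaction type is the ruthenium-catalysed cross-metathesis of allylarenes, free ortho-allylphenols included, with 2-methyl-2-butene to give prenylarenes. No ring closes and no stereocentre is created; C2, set in step 6, is not touched by the neutral catalyst, which tolerates the ketone, the aryl ether and the free phenol. The step needs cross-metathesis to outrun homodimerisation and must avoid migration of the allyl double bonds into conjugation; the large excess of the trisubstituted partner, the inertness of the trisubstituted product alkenes (which makes the diprenyl compound a sink) and benzoquinone as a scavenger of ruthenium hydrides should secure both. Ring-closing metathesis between the two chains is excluded, because they sit meta to each other on ring A and would have to form a seven-membered meta-bridged ring.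

## Compound list

1 | 7-hydroxy-4H-chromen-4-one (7-hydroxychromone) | O=c1ccoc2cc(O)ccc12 | starting material
2 | allyl bromide (3-bromoprop-1-ene) | C=CCBr | starting material
3 | 7-(allyloxy)-4H-chromen-4-one | O=c1ccoc2cc(OCC=C)ccc12 | intermediate
4 | 8-allyl-8H-chromene-4,7-dione (C8 ortho-dienone, racemic at C8, not isolated) | C=CCC1C(=O)C=CC2=C1OC=CC2=O | intermediate
5 | 8-allyl-7-hydroxy-4H-chromen-4-one | O=c1ccoc2c(CC=C)c(O)ccc12 | intermediate
6 | 8-allyl-7-(allyloxy)-4H-chromen-4-one | O=c1ccoc2c(CC=C)c(OCC=C)ccc12 | intermediate
7 | 6,8-diallyl-6H-chromene-4,7-dione (C6 ortho-dienone, racemic at C6, not isolated) | C=CCC1C=C2C(=O)C=COC2=C(CC=C)C1=O | intermediate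
8 | 6,8-diallyl-7-hydroxy-4H-chromen-4-one | O=c1ccoc2c(CC=C)c(O)c(CC=C)cc12 | intermediate
9 | 6,8-diallyl-7-[(tert-butyldimethylsilyl)oxy]-4H-chromen-4-one | O=c1ccoc2c(CC=C)c(O[Si](C)(C)C(C)(C)C)c(CC=C)cc12 | intermediate
10 | 4-methoxyphenylboronic acid | COc1ccc(B(O)O)cc1 | starting material
11 | (2S)-6,8-diallyl-7-[(tert-butyldimethylsilyl)oxy]-2-(4-methoxyphenyl)chroman-4-one | COc1ccc([C@@H]2CC(=O)c3cc(CC=C)c(O[Si](C)(C)C(C)(C)C)c(CC=C)c3O2)cc1 | intermediate
12 | (2S)-6,8-diallyl-7-hydroxy-2-(4-methoxyphenyl)chroman-4-one | COc1ccc([C@@H]2CC(=O)c3cc(CC=C)c(O)c(CC=C)c3O2)cc1 | intermediate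
13 | 2-methyl-2-butene | CC=C(C)C | starting material
14 | (2S)-8-allyl-7-hydroxy-2-(4-methoxyphenyl)-6-(3-methylbut-2-enyl)chroman-4-one (not isolated) | COc1ccc([C@@H]2CC(=O)c3cc(CC=C(C)C)c(O)c(CC=C)c3O2)cc1 | intermediate
15 | (2S)-6-allyl-7-hydroxy-2-(4-methoxyphenyl)-8-(3-methylbut-2-enyl)chroman-4-one (not isolated) | COc1ccc([C@@H]2CC(=O)c3cc(CC=C)c(O)c(CC=C(C)C)c3O2)cc1 | intermediate
16 | (2S)-7-hydroxy-2-(4-methoxyphenyl)-6,8-bis(3-methylbut-2-enyl)chroman-4-one (the target natural flavanone) | COc1ccc([C@@H]2CC(=O)c3cc(CC=C(C)C)c(O)c(CC=C(C)C)c3O2)cc1 | target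

## Step count and risks

Total step count: 8. Longest linear sequence: 8 steps (1 to 16).

Steps most likely to fail:

1. Step 6. Aryl transfer to the electron-rich, fully substituted chromone may be slow, so that protodeboronation of the boronic acid or loss of the silyl ether in the basic aqueous medium overtakes insertion, or facial discrimination may be insufficient. Fallback: setting out from 9 and 10, the addition is run with the more active achiral catalyst [Rh(OH)(cod)]2 in dioxane/H2O at 60 °C and should give racemic 6,8-diallyl-7-[(tert-butyldimethylsilyl)oxy]-2-(4-methoxyphenyl)chroman-4-one F1 in place of the single enantiomer. Kinetic resolution of this racemate by asymmetric transfer hydrogenation (Cp*RhCl[(R,R)-TsDPEN], HCO2H/Et3N, EtOAc, rt) is expected to reduce the 2R ketone to cis-(2R,4R)-6,8-diallyl-7-[(tert-butyldimethylsilyl)oxy]-2-(4-methoxyphenyl)chroman-4-ol F2 while the 2S ketone is left untouched. Chromatographic separation of ketone from alcohol returns the route at 11.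

2. Step 8. The double exchange may stall at the mono-prenyl stage, or ruthenium hydrides may move the allyl double bonds into conjugation with ring A faster than metathesis proceeds. Fallback: setting out from 11, one-pot dihydroxylation and periodate cleavage (cat. OsO4, NaIO4, 2,6-lutidine, dioxane/H2O) should pass through (2S)-7-[(tert-butyldimethylsilyl)oxy]-6,8-bis(2,3-dihydroxypropyl)-2-(4-methoxyphenyl)chroman-4-one F3 and end at (2S)-7-[(tert-butyldimethylsilyl)oxy]-2-(4-methoxyphenyl)-6,8-bis(2-oxoethyl)chroman-4-one F4 as the dialdehyde. Double Wittig olefination with isopropylidenetriphenylphosphorane (from isopropyltriphenylphosphonium iodide and n-BuLi, THF, −78 °C, kept cold so that the aldehydes react before the C4 aryl ketone or C3 enolisation intervene) should give (2S)-7-[(tert-butyldimethylsilyl)oxy]-2-(4-methoxyphenyl)-6,8-bis(3-methylbut-2-enyl)chroman-4-one F5 as the silyl ether. Buffered fluoride as in step 7 returns the route at 16.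

3. Step 4. Migration to the less activated C6 demands the highest temperature of the route, so thermal degradation of the pyranone or closure of the phenol onto a neighbouring allyl group to a dihydrofuran may compete with the rearrangement. Fallback: setting out from 1, double ortho-iodination (NIS, 2.2 equiv, cat. TFA, MeCN) should give 7-hydroxy-6,8-diiodo-4H-chromen-4-one F6 as the only new compound, and double Stille allylation (allyltributylstannane, Pd(PPh3)4, DMF, 90 °C) returns the route at 8, so that steps 1 to 4 are replaced.

Further compounds
F1 | step 6 | racemic 6,8-diallyl-7-[(tert-butyldimethylsilyl)oxy]-2-(4-methoxyphenyl)chroman-4-one | COc1ccc(C2CC(=O)c3cc(CC=C)c(O[Si](C)(C)C(C)(C)C)c(CC=C)c3O2)cc1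
F2 | step 6 | cis-(2R,4R)-6,8-diallyl-7-[(tert-butyldimethylsilyl)oxy]-2-(4-methoxyphenyl)chroman-4-ol | COc1ccc([C@H]2C[C@@H](O)c3cc(CC=C)c(O[Si](C)(C)C(C)(C)C)c(CC=C)c3O2)cc1
F3 | step 8 | (2S)-7-[(tert-butyldimethylsilyl)oxy]-6,8-bis(2,3-dihydroxypropyl)-2-(4-methoxyphenyl)chroman-4-one (mixture at the carbinol centres) | COc1ccc([C@@H]2CC(=O)c3cc(CC(O)CO)c(O[Si](C)(C)C(C)(C)C)c(CC(O)CO)c3O2)cc1
F4 | step 8 | (2S)-7-[(tert-butyldimethylsilyl)oxy]-2-(4-methoxyphenyl)-6,8-bis(2-oxoethyl)chroman-4-one | COc1ccc([C@@H]2CC(=O)c3cc(CC=O)c(O[Si](C)(C)C(C)(C)C)c(CC=O)c3O2)cc1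
F5 | step 8 | (2S)-7-[(tert-butyldimethylsilyl)oxy]-2-(4-methoxyphenyl)-6,8-bis(3-methylbut-2-enyl)chroman-4-one | COc1ccc([C@@H]2CC(=O)c3cc(CC=C(C)C)c(O[Si](C)(C)C(C)(C)C)c(CC=C(C)C)c3O2)cc1
F6 | step 4 | 7-hydroxy-6,8-diiodo-4H-chromen-4-one | O=c1ccoc2c(I)c(O)c(I)cc12
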